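## Retrosynthetic overview

- **Feature:** in ring C the C3–C4 bond joins the carbinol carbon C3 to the carbonyl carbon C4, which sits on ring A at C4a. Read as a C3=C4 double bond with a silyloxy group on C4, it is the alkene of a cyclic silyl enol ether, a 4-silyloxy-2H-chromene.
- **Late stage:** target ⇒ desilylation and Rubottom oxidation (C3–O, anti to the C2 aryl group) ⇒ 4-silyloxy-2H-chromene ⇒ ring-closing metathesis (C3=C4) ⇒ aryl 1-arylallyl ether with an ortho 1-(silyloxy)vinyl group.
- **Fragments:** diene ⇒ enol silylation and iridium-catalysed asymmetric allylic etherification (O1–C2, sets C2) ⇒ ring-A 2-hydroxyacetophenone + ring-B cinnamyl carbonate. Each prenyl group ⇒ Stille coupling of a silylated bromophenol.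
- **Ring order:** rings A and B are bought as arenes. Ring C is the only ring made, and it is closed in the metathesis step.

Key step: step 10

Conventions: flavanone numbering (O1, C2, C3, C4, C4a–C8a, ring B primed) is used throughout; prenyl = 3-methylbut-2-enyl; TBS = tert-butyldimethylsilyl.

Assumption: the (Sa,Sc,Sc) phosphoramidite is taken to give the (S)-configured branched ether in step 8, by analogy with simple cinnamyl carbonates and phenoxides. If a configurational check shows the opposite sense, the equally available antipodal ligand is used.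

## Route

Step 1
Reactants: 1 1-(5-bromo-2,4-dihydroxyphenyl)ethanone
Product: 2 1-[5-bromo-4-(tert-butyldimethylsilyloxy)-2-hydroxyphenyl]ethanone
Conditions: TBSCl (1.05 equiv), imidazole (2 equiv), CH2Cl2, 0 °C → rt
Reagents that add atoms: tert-butyldimethylsilyl chloride, CC(C)(C)[Si](C)(C)Cl
Why: Imidazole-promoted silyl ether formation is selective because the 2-OH is tied up in a hydrogen bond to the acetyl oxygen, so only the free and more acidic 4-OH reacts.

Step 2
Reactants: 2 1-[5-bromo-4-(tert-butyldimethylsilyloxy)-2-hydroxyphenyl]ethanone; 3 tributyl(3-methylbut-2-enyl)stannane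
Product: 4 1-[4-(tert-butyldimethylsilyloxy)-2-hydroxy-5-(3-methylbut-2-enyl)phenyl]ethanone
Conditions: Pd(PPh3)4 (5 mol %), toluene, 110 °C
Reagents that add atoms: none
Why: Stille coupling of the aryl bromide with the allylic stannane needs neither base nor fluoride, so the silyl ether para to the ketone (which the basic medium of a boronate coupling would strip) survives, and C–C reductive elimination at the unhindered CH2 end of the allyl ligand should give the linear prenyl arene.

Step 3
Reactants: 5 3-bromo-4-hydroxybenzaldehyde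
Product: 6 3-bromo-4-(tert-butyldimethylsilyloxy)benzaldehyde
Conditions: TBSCl (1.1 equiv), imidazole (2 equiv), CH2Cl2, rt
Reagents that add atoms: tert-butyldimethylsilyl chloride, CC(C)(C)[Si](C)(C)Cl
Why: Standard imidazole-promoted silylation of the only hydroxyl group.

Step 4
Reactants: 6 3-bromo-4-(tert-butyldimethylsilyloxy)benzaldehyde; 3 tributyl(3-methylbut-2-enyl)stannane
Product: 7 4-(tert-butyldimethylsilyloxy)-3-(3-methylbut-2-enyl)benzaldehyde
Conditions: Pd(PPh3)4 (5 mol %), toluene, 110 °C
Reagents that add atoms: none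
Why: Stille coupling as in step 2; the neutral stannane should leave the aldehyde alone, whereas a heated allylboronate would add to it, and the prenyl group is again delivered through its CH2 terminus.

Step 5
Reactants: 7 4-(tert-butyldimethylsilyloxy)-3-(3-methylbut-2-enyl)benzaldehyde
Product: 8 ethyl (E)-3-[4-(tert-butyldimethylsilyloxy)-3-(3-methylbut-2-enyl)phenyl]prop-2-enoate
Conditions: Ph3P=CHCO2Et (1.2 equiv), CH2Cl2, rt
Reagents that add atoms: ethyl (triphenylphosphoranylidene)acetate, CCOC(=O)C=P(c1ccccc1)(c1ccccc1)c1ccccc1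
Why: Wittig olefination with a stabilised ylide is base-free, spares the labile aryl silyl ether and gives the E-cinnamate under the usual bias of stabilised ylides.

Step 6
Reactants: 8 ethyl (E)-3-[4-(tert-butyldimethylsilyloxy)-3-(3-methylbut-2-enyl)phenyl]prop-2-enoate
Product: 9 (E)-3-[4-(tert-butyldimethylsilyloxy)-3-(3-methylbut-2-enyl)phenyl]prop-2-en-1-ol
Conditions: i-Bu2AlH (2.3 equiv), CH2Cl2, −78 °C; aq. potassium sodium tartrate
Reagents that add atoms: none
Why: 1,2-Reduction of the conjugated ester by i-Bu2AlH at low temperature gives the allylic alcohol without touching the alkenes or the silyl ether.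

Step 7
Reactants: 9 (E)-3-[4-(tert-butyldimethylsilyloxy)-3-(3-methylbut-2-enyl)phenyl]prop-2-en-1-ol
Product: 10 (E)-3-[4-(tert-butyldimethylsilyloxy)-3-(3-methylbut-2-enyl)phenyl]prop-2-enyl methyl carbonate
Conditions: ClCO2Me (1.3 equiv), pyridine (2 equiv), CH2Cl2, 0 °C
Reagents that add atoms: methyl chloroformate, COC(=O)Cl
Why: Acylation of the primary allylic alcohol with a chloroformate gives the linear carbonate, the standard leaving group for iridium-catalysed allylic substitution.

Step 8
Reactants: 4 1-[4-(tert-butyldimethylsilyloxy)-2-hydroxy-5-(3-methylbut-2-enyl)phenyl]ethanone; 10 (E)-3-[4-(tert-butyldimethylsilyloxy)-3-(3-methylbut-2-enyl)phenyl]prop-2-enyl methyl carbonate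
Product: 11 1-[4-(tert-butyldimethylsilyloxy)-5-(3-methylbut-2-enyl)-2-{(1S)-1-[4-(tert-butyldimethylsilyloxy)-3-(3-methylbut-2-enyl)phenyl]prop-2-enyloxy}phenyl]ethanone
Conditions: [Ir(cod)Cl]2 (2 mol %), (Sa,Sc,Sc)-(1,1'-binaphthalene-2,2'-diyl) N,N-bis(1-phenylethyl)phosphoramidite (4 mol %), n-PrNH2, THF, 50 °C, then evaporation; 4 (1.2 equiv), 10, K3PO4 (1 equiv, anhydrous), THF, 25 °C
Reagents that add atoms: none
Why: Iridium–phosphoramidite-catalysed asymmetric allylic etherification: the cyclometalated monovalent iridium catalyst ionises the carbonate to an allyl complex of trivalent iridium, the phenoxide (kept at low concentration by K3PO4 and the released methoxide) attacks the aryl-bearing terminus anti to the metal to give the branched ether, and the chiral ligand fixes which allyl face is bound and thereby sets C2 as S.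

Step 9
Reactants: 11 1-[4-(tert-butyldimethylsilyloxy)-5-(3-methylbut-2-enyl)-2-{(1S)-1-[4-(tert-butyldimethylsilyloxy)-3-(3-methylbut-2-enyl)phenyl]prop-2-enyloxy}phenyl]ethanone
Product: 12 (S)-aryl 1-arylallyl ether in which ring A is 5-(tert-butyldimethylsilyloxy)-4-(3-methylbut-2-enyl)-2-[1-(tert-butyldimethylsilyloxy)vinyl]phenyl and ring B is 4-(tert-butyldimethylsilyloxy)-3-(3-methylbut-2-enyl)phenyl
Conditions: Et3N (3 equiv), then TBSOTf (1.5 equiv), CH2Cl2, −20 → 0 °C
Reagents that add atoms: tert-butyldimethylsilyl trifluoromethanesulfonate, CC(C)(C)[Si](C)(C)OS(=O)(=O)C(F)(F)F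
Why: Soft enolisation of the aryl methyl ketone (silyl triflate and tertiary amine) can give only the terminal enol ether, the amine added first buffers the Lewis acid so that the ionisable C2–O1 bond is spared, and the excess reagent re-silylates any phenol bared in step 8.

Step 10
Reactants: 12 (S)-aryl 1-arylallyl ether with the ortho 1-(tert-butyldimethylsilyloxy)vinyl group
Product: 13 (2S)-4,7-bis(tert-butyldimethylsilyloxy)-2-[4-(tert-butyldimethylsilyloxy)-3-(3-methylbut-2-enyl)phenyl]-6-(3-methylbut-2-enyl)-2H-chromene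
Conditions: second-generation Grubbs catalyst RuCl2(H2IMes)(PCy3)(=CHPh) (5–10 mol %), CH2Cl2 (0.005 M), 40 °C, argon sparge, dark
Reagents that add atoms: none
Why: The ruthenium benzylidene exchanges first with the only monosubstituted alkene, the C2 vinyl group, and the new alkylidene adds intramolecularly across the CH2=C(OTBS)Ar unit; cycloreversion of the ruthenacyclobutane forms the C3=C4 bond and a ruthenium methylidene that carries the chain with loss of ethylene. The closest known reaction types are ring-closing metathesis of acyclic tert-butyldimethylsilyl enol ethers with terminal alkenes to cyclic silyl enol ethers, and of 2-alkenylphenyl allyl ethers to 2H-chromenes. Ring C is closed as a six-membered ring from a 1,7-diene whose central atoms C4a and C8a are held ortho on ring A, so closure is entropically favoured and is made irreversible by sparging out ethylene. No stereocentre is formed, since the C–H and C–O bonds at C2 are not touched, and the mild temperature and exclusion of light guard against oxa-6π ring opening of the 2H-chromene, the only racemisation channel. The step needs chemoselectivity for the two terminal alkenes over the two trisubstituted prenyl alkenes, and this is secured by their lower substitution, by high dilution that disfavours intermolecular events, and by the fact that neither prenyl group can reach a reacting alkene through a ring of reasonable size.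

Step 11
Reactants: 13 (2S)-4,7-bis(tert-butyldimethylsilyloxy)-2-[4-(tert-butyldimethylsilyloxy)-3-(3-methylbut-2-enyl)phenyl]-6-(3-methylbut-2-enyl)-2H-chromene
Product: 15 (2R,3R)-3,7-bis(tert-butyldimethylsilyloxy)-2-[4-(tert-butyldimethylsilyloxy)-3-(3-methylbut-2-enyl)phenyl]-6-(3-methylbut-2-enyl)chroman-4-one, via 4-silyloxy-3,4-epoxyflavan 14 (not isolated)
Conditions: dimethyldioxirane (1.0 equiv, acetone solution), CH2Cl2, −78 °C, then → 0 °C
Reagents that add atoms: dimethyldioxirane, CC1(C)OO1
Why: Rubottom oxidation: the electrophilic dioxirane should pick the C3=C4 bond, which is pushed by the 4-silyloxy group and by the ortho- and para-oxygenated ring A and is thus far more electron-rich than the prenyl alkenes, and attack it on the face anti to the adjacent C2 aryl group, after which the silyloxy epoxide opens at benzylic C4 with 1,4-shift of silicon to give the trans (3R) silyl ether, also the thermodynamically preferred diequatorial isomer (C2 is now called R only because oxygenated C3 outranks C1').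

Step 12
Reactants: 15 (2R,3R)-3,7-bis(tert-butyldimethylsilyloxy)-2-[4-(tert-butyldimethylsilyloxy)-3-(3-methylbut-2-enyl)phenyl]-6-(3-methylbut-2-enyl)chroman-4-one
Product: 16 lespeflorin B1, (2R,3R)-3,7-dihydroxy-2-[4-hydroxy-3-(3-methylbut-2-enyl)phenyl]-6-(3-methylbut-2-enyl)chroman-4-one
Conditions: HF·pyridine, pyridine, THF, 0 °C → rt (polypropylene vessel)
Reagents that add atoms: none
Why: Fluoride-driven cleavage of the two aryl and one secondary silyl ether under buffered, weakly acidic conditions avoids the phenoxide and enolate formation that would open ring C or epimerise C2 and C3, and is too mild to cyclise the ortho-prenylphenols.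

## Compound list

1 | 1-(5-bromo-2,4-dihydroxyphenyl)ethanone | CC(=O)c1cc(Br)c(O)cc1O | starting material
2 | 1-[5-bromo-4-(TBS-oxy)-2-hydroxyphenyl]ethanone | CC(=O)c1cc(Br)c(O[Si](C)(C)C(C)(C)C)cc1O | intermediate
3 | tributyl(3-methylbut-2-enyl)stannane | CCCC[Sn](CCCC)(CCCC)CC=C(C)C | starting material
4 | 1-[4-(TBS-oxy)-2-hydroxy-5-prenylphenyl]ethanone | CC(=O)c1cc(CC=C(C)C)c(O[Si](C)(C)C(C)(C)C)cc1O | intermediate
5 | 3-bromo-4-hydroxybenzaldehyde | O=Cc1ccc(O)c(Br)c1 | starting material
6 | 3-bromo-4-(TBS-oxy)benzaldehyde | O=Cc1ccc(O[Si](C)(C)C(C)(C)C)c(Br)c1 | intermediate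
7 | 4-(TBS-oxy)-3-prenylbenzaldehyde | CC(C)=CCc1cc(C=O)ccc1O[Si](C)(C)C(C)(C)C | intermediate
8 | ethyl (E)-3-[4-(TBS-oxy)-3-prenylphenyl]prop-2-enoate | CCOC(=O)/C=C/c1ccc(O[Si](C)(C)C(C)(C)C)c(CC=C(C)C)c1 | intermediate
9 | (E)-3-[4-(TBS-oxy)-3-prenylphenyl]prop-2-en-1-ol | OC/C=C/c1ccc(O[Si](C)(C)C(C)(C)C)c(CC=C(C)C)c1 | intermediate
10 | (E)-3-[4-(TBS-oxy)-3-prenylphenyl]prop-2-enyl methyl carbonate | COC(=O)OC/C=C/c1ccc(O[Si](C)(C)C(C)(C)C)c(CC=C(C)C)c1 | intermediate
11 | (S)-branched aryl 1-arylallyl ether of acetophenone 4 | CC(C)=CCc1cc([C@H](C=C)Oc2cc(O[Si](C)(C)C(C)(C)C)c(CC=C(C)C)cc2C(C)=O)ccc1O[Si](C)(C)C(C)(C)C | intermediate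
12 | (S)-aryl 1-arylallyl ether with ortho 1-(TBS-oxy)vinyl group (metathesis precursor) | CC(C)=CCc1cc([C@H](C=C)Oc2cc(O[Si](C)(C)C(C)(C)C)c(CC=C(C)C)cc2C(=C)O[Si](C)(C)C(C)(C)C)ccc1O[Si](C)(C)C(C)(C)C | intermediate
13 | (2S)-2-aryl-4,7-bis(TBS-oxy)-6-prenyl-2H-chromene (metathesis product) | CC(C)=CCc1cc([C@H]2Oc3cc(O[Si](C)(C)C(C)(C)C)c(CC=C(C)C)cc3C(O[Si](C)(C)C(C)(C)C)=C2)ccc1O[Si](C)(C)C(C)(C)C | intermediate
14 | 3,4-epoxide of 13, epoxide oxygen anti to the C2 aryl group | CC(C)=CCc1cc([C@H]2Oc3cc(O[Si](C)(C)C(C)(C)C)c(CC=C(C)C)cc3[C@]4(O[Si](C)(C)C(C)(C)C)O[C@H]24)ccc1O[Si](C)(C)C(C)(C)C | intermediate (not isolated)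
15 | (2R,3R)-3,7,4'-tris(TBS-oxy)-6,3'-diprenylflavan-4-one | CC(C)=CCc1cc([C@H]2Oc3cc(O[Si](C)(C)C(C)(C)C)c(CC=C(C)C)cc3C(=O)[C@@H]2O[Si](C)(C)C(C)(C)C)ccc1O[Si](C)(C)C(C)(C)C | intermediate
16 | lespeflorin B1 | CC(C)=CCc1cc([C@H]2Oc3cc(O)c(CC=C(C)C)cc3C(=O)[C@@H]2O)ccc1O | target

## Step count and risks

Total step count: 12. Longest linear sequence: 10 steps (5 → 16, steps 3–12).

**Step 10 (ring-closing metathesis).**
- What may go wrong: the alkylidene loaded on the C2 vinyl group may close too slowly onto the hindered 1,1-disubstituted silyl enol ether. Catalyst decay, migration of the allyl ether double bond or metathesis at the prenyl groups would then take over.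
- Fallback: ring C is closed at O1–C2 instead, and the same enol ether is then made from the ketone. It sets out from 4 and 7 and comes back at 13.
- The dianion of 4 (LiN(SiMe3)2, 2.2 equiv, THF, −78 °C) is C-acylated with 1-(tert-butoxycarbonyl)imidazole to the tert-butyl β-keto ester F1.
- Knoevenagel condensation of this ester with 7 (piperidine, AcOH, toluene, molecular sieves) gives the alkylidene β-keto ester F2.
- A cinchona-alkaloid-derived bifunctional thiourea (the pseudoenantiomer that leads to 2S; toluene, −25 °C) promotes asymmetric intramolecular oxa-Michael addition to the tert-butyl flavanone-3-carboxylate F3.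
- TsOH (toluene, 80 °C) effects dealkylative decarboxylation to the (2S)-flavanone F4.
- Et3N/TBSOTf as in step 9 gives 13 and re-silylates any phenol bared by the acid.

**Step 11 (Rubottom oxidation).**
- What may go wrong: oxygen transfer to the two prenyl double bonds may compete with oxidation of the hindered enol ether, and attack anti to the aryl group may be incomplete.
- Fallback: the prenyl groups are installed only after C3 is oxygenated. It sets out from 2 and 6 and comes back at 15.
- Aldehyde 6 is carried, without prenylation, through the reactions of steps 5–7 to the bromo cinnamate F5, the bromo cinnamyl alcohol F6 and the bromo cinnamyl methyl carbonate F7.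
- Etherification with 2 under the conditions of step 8 gives the (S)-dibromo ether F8. Enol silylation then gives the dibromo diene F9, and ring-closing metathesis gives the dibromo chromene F10.
- With no other alkene left, dimethyldioxirane can be used in excess. It should give, through the dibromo silyloxy epoxide F11, the (2R,3R)-dibromo tris(silyl ether) F12.
- A twofold Stille coupling with 3 (Pd(PPh3)4, toluene, 110 °C) installs both prenyl groups under neutral conditions and gives 15.

**Step 8 (asymmetric allylic etherification).**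
- What may go wrong: O-attack by the hydrogen-bonded, weakly nucleophilic 2-acylphenoxide may be slow. Re-ionisation of the electron-rich branched ether by the catalyst would then erode the configuration at C2 and let material drift to the linear ether.
- Fallback: the stereocentre is set by C–C bond formation and the O1–C2 bond by stereoinvertive substitution. It sets out from 7 and comes back at 11.
- Catalytic enantioselective addition of divinylzinc (from vinylmagnesium bromide and ZnCl2) to 7 in the presence of (+)-3-exo-(dimethylamino)isoborneol gives the (R)-allylic alcohol F13.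
- Mitsunobu reaction of this alcohol with phenol 4 (PPh3, diisopropyl azodicarboxylate, toluene, −20 °C) proceeds by SN2 displacement with inversion and gives 11.

## Further compounds

F1 | step 10 | tert-butyl 3-[4-(TBS-oxy)-2-hydroxy-5-prenylphenyl]-3-oxopropanoate | CC(C)=CCc1cc(C(=O)CC(=O)OC(C)(C)C)c(O)cc1O[Si](C)(C)C(C)(C)C
F2 | step 10 | tert-butyl 2-[4-(TBS-oxy)-2-hydroxy-5-prenylbenzoyl]-3-[4-(TBS-oxy)-3-prenylphenyl]prop-2-enoate (alkene geometry not defined) | CC(C)=CCc1cc(C=C(C(=O)OC(C)(C)C)C(=O)c2cc(CC=C(C)C)c(O[Si](C)(C)C(C)(C)C)cc2O)ccc1O[Si](C)(C)C(C)(C)C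
F3 | step 10 | tert-butyl (2S)-7,4'-bis(TBS-oxy)-6,3'-diprenyl-4-oxoflavan-3-carboxylate (C3 epimerisable) | CC(C)=CCc1cc([C@H]2Oc3cc(O[Si](C)(C)C(C)(C)C)c(CC=C(C)C)cc3C(=O)C2C(=O)OC(C)(C)C)ccc1O[Si](C)(C)C(C)(C)C
F4 | step 10 | (2S)-7,4'-bis(TBS-oxy)-6,3'-diprenylflavanone | CC(C)=CCc1cc([C@H]2Oc3cc(O[Si](C)(C)C(C)(C)C)c(CC=C(C)C)cc3C(=O)C2)ccc1O[Si](C)(C)C(C)(C)C
F5 | step 11 | ethyl (E)-3-[3-bromo-4-(TBS-oxy)phenyl]prop-2-enoate | CCOC(=O)/C=C/c1ccc(O[Si](C)(C)C(C)(C)C)c(Br)c1
F6 | step 11 | (E)-3-[3-bromo-4-(TBS-oxy)phenyl]prop-2-en-1-ol | OC/C=C/c1ccc(O[Si](C)(C)C(C)(C)C)c(Br)c1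
F7 | step 11 | (E)-3-[3-bromo-4-(TBS-oxy)phenyl]prop-2-enyl methyl carbonate | COC(=O)OC/C=C/c1ccc(O[Si](C)(C)C(C)(C)C)c(Br)c1
F8 | step 11 | 1-[5-bromo-4-(TBS-oxy)-2-{(1S)-1-[3-bromo-4-(TBS-oxy)phenyl]prop-2-enyloxy}phenyl]ethanone | Brc1cc([C@H](C=C)Oc2cc(O[Si](C)(C)C(C)(C)C)c(Br)cc2C(C)=O)ccc1O[Si](C)(C)C(C)(C)C
F9 | step 11 | (S)-dibromo aryl 1-arylallyl ether with ortho 1-(TBS-oxy)vinyl group | Brc1cc([C@H](C=C)Oc2cc(O[Si](C)(C)C(C)(C)C)c(Br)cc2C(=C)O[Si](C)(C)C(C)(C)C)ccc1O[Si](C)(C)C(C)(C)C
F10 | step 11 | (2S)-6-bromo-2-[3-bromo-4-(TBS-oxy)phenyl]-4,7-bis(TBS-oxy)-2H-chromene | Brc1cc([C@H]2Oc3cc(O[Si](C)(C)C(C)(C)C)c(Br)cc3C(O[Si](C)(C)C(C)(C)C)=C2)ccc1O[Si](C)(C)C(C)(C)C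
F11 | step 11 | 3,4-epoxide of F10, epoxide oxygen anti to the C2 aryl group | Brc1cc([C@H]2Oc3cc(O[Si](C)(C)C(C)(C)C)c(Br)cc3[C@]4(O[Si](C)(C)C(C)(C)C)O[C@H]24)ccc1O[Si](C)(C)C(C)(C)C
F12 | step 11 | (2R,3R)-6,3'-dibromo-3,7,4'-tris(TBS-oxy)flavan-4-one | Brc1cc([C@H]2Oc3cc(O[Si](C)(C)C(C)(C)C)c(Br)cc3C(=O)[C@@H]2O[Si](C)(C)C(C)(C)C)ccc1O[Si](C)(C)C(C)(C)C
F13 | step 8 | (1R)-1-[4-(TBS-oxy)-3-prenylphenyl]prop-2-en-1-ol | CC(C)=CCc1cc([C@@H](C=C)O)ccc1O[Si](C)(C)C(C)(C)C
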